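**Plan**
- Retrosynthetic cuts: the lactone bond O1'–C2' (oxygen taken out and C2' rejoined to C5', giving a 4-hydroxycyclobutenone); C4'–CH3 and C5'–C15 (MeLi and an allylbarium onto isopropyl semisquarate); C13=C14 (olefination of a C13 methyl ketone); C18–O and C8–O (back to the 4α-methyl and the C8=C17 alkene of (+)-larixol).
- Enabling feature: the ring O1'–C2'(=O)–C3'H=C4'(CH3)–C5' is the carbocycle C2'–C3'–C4'–C5' of a cyclobutenone with one oxygen inserted between C5' and C2'. C15H2 lies between C5' and the C13=C14 alkene, so loss of one of its protons completes the conjugated triene.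
- Forward order: rings A and B come with larixol. C8 is hydrated, the side chain is trimmed to the ketone, C18 is oxidised from the 6α-oxygen, and the chain is rebuilt to the E-allylic chloride. This is joined to the four-membered ring and methylated; the lactone ring is formed last, before desilylation.
- Stereochemistry: C5, C6, C9 and C10 from larixol; C8 from α-face epoxidation and hydride opening; C4 from a 1,5-hydrogen transfer that reaches only the 4α-methyl; 13E from the olefination (minor isomer removed); Z at C5'=C15 from the C4' methyl in the ring expansion.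

Key step: step 15

Remark on the chemistry: labdane numbering is used for the decalin and chain and primed locants for the lactone ring; (+)-larixol is assumed to be purchasable; C13 of the cyclic methyl ketals and the carbinol carbons of the four-membered-ring intermediates are carried as epimer mixtures (drawn without descriptor) because these centres are destroyed later.

**Route**

Step 1
Reactants: 1 diisopropyl squarate
Product: 3 3-isopropoxycyclobut-3-ene-1,2-dione (isopropyl semisquarate), via 4-hydroxy-2,3-diisopropoxycyclobutenone 2 (not isolated)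
Conditions: LiAlH(OtBu)3, THF, −78 → 0 °C; then 6 M aq. HCl, CH2Cl2, rt
Reagents that add atoms: water (O)
Why: The hindered hydride adds once to a squarate carbonyl and acid then ionises the carbinol, water adds at the distal alkoxy carbon and isopropanol is lost (reduction followed by Stork–Danheiser-type transposition of a vinylogous ester), the standard entry to semisquarates.

Step 2
Reactants: 4 (+)-larixol
Product: 5 (13S)-8α,17-epoxylabd-14-ene-6α,13-diol
Conditions: mCPBA (1.05 equiv), NaHCO3, CH2Cl2, 0 °C
Reagents that add atoms: mCPBA (OOC(=O)c1cccc(Cl)c1)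
Why: Prilezhaev epoxidation is faster at the 1,1-disubstituted C8=C17 alkene than at the monosubstituted vinyl group, and the peracid comes from the α-face because the axial C20 methyl shields the β-face, so the new C8–O bond is α.

Step 3
Reactants: 5 (13S)-8α,17-epoxylabd-14-ene-6α,13-diol
Product: 6 (13S)-labd-14-ene-6α,8α,13-triol
Conditions: LiAlH4, THF, 0 °C → reflux; H2O, aq. NaOH work-up
Reagents that add atoms: none
Why: Hydride opens the spiro-epoxide by SN2 attack at the unsubstituted C17 (reductive epoxide opening), which leaves the C8–O bond untouched and delivers the 8α-hydroxy-8β-methyl arrangement.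

Step 4
Reactants: 6 (13S)-labd-14-ene-6α,8α,13-triol
Product: 7 6α,8α-dihydroxy-14,15-dinorlabdan-13-one
Conditions: KMnO4, BnEt3NCl (cat.), CH2Cl2/H2O, 0 °C → rt
Reagents that add atoms: none
Why: Permanganate dihydroxylates the vinyl group and cleaves the 13,14-glycol so formed (oxidative degradation of a tertiary vinyl carbinol to a methyl ketone, long used on sclareol-type side chains), while the hindered 6α-hydroxyl and the tertiary 8-hydroxyl are left alone under cold neutral conditions.

Step 5
Reactants: 7 6α,8α-dihydroxy-14,15-dinorlabdan-13-one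
Product: 8 8α,13-epoxy-13-methoxy-14,15-dinorlabdan-6α-ol (cyclic methyl ketal)
Conditions: MeOH, PPTS (cat.), 3 Å molecular sieves, rt; Et3N quench
Reagents that add atoms: methanol (CO)
Why: Acid-catalysed mixed ketalisation closes the 8α-oxygen onto C13 in a six-membered ring and caps it as the methyl ketal, which masks both the tertiary alcohol and the ketone and leaves the 6α-hydroxyl as the only free OH.

Step 6
Reactants: 8 8α,13-epoxy-13-methoxy-14,15-dinorlabdan-6α-ol
Product: 11 6α,18:8α,13-diepoxy-13-methoxy-14,15-dinorlabdane, via alkyl hypoiodite 9 (not isolated), via 18-iodo alcohol 10 (not isolated)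
Conditions: PhI(OAc)2, I2, cyclohexane, hν (tungsten lamp), 40 °C
Reagents that add atoms: none
Why: Suárez hypoiodite reaction: light cleaves the O–I bond, the 6α-alkoxy radical takes a hydrogen by 1,5-transfer from the equatorial 4α-methyl, whose C–H bonds lie parallel to the C6–O bond and about 2.6 Å away whereas the axial 4β-methyl and C20 are out of reach, and the C18 iodide then closes to the tetrahydrofuran, so the C4 configuration is set by this proximity.

Step 7
Reactants: 11 6α,18:8α,13-diepoxy-13-methoxy-14,15-dinorlabdane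
Product: 12 8α,13-epoxy-13-methoxy-14,15-dinorlabdan-18,6α-olide
Conditions: RuCl3·xH2O (cat.), NaIO4, NaHCO3, EtOAc/MeCN/H2O, rt
Reagents that add atoms: sodium periodate ([Na+].[O-]I(=O)(=O)=O)
Why: RuO4 formed in the flask oxidises the ether methylene C18 in preference to the more hindered ether methine C6 (ether-to-lactone oxidation), and the bicarbonate buffer keeps the methyl ketal intact.

Step 8
Reactants: 12 8α,13-epoxy-13-methoxy-14,15-dinorlabdan-18,6α-olide
Product: 14 6α,8α,18-trihydroxy-14,15-dinorlabdan-13-one, via diol ketal 13 (not isolated)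
Conditions: LiAlH4, THF, 0 °C → rt; then 1 M aq. HCl, THF, rt
Reagents that add atoms: water (O)
Why: LiAlH4 reduces the γ-lactone to the 6α,18-diol and the acidic work-up hydrolyses the mixed ketal to the 8α-hydroxy ketone (lactone reduction then ketal hydrolysis), with no stereocentre involved.

Step 9
Reactants: 14 6α,8α,18-trihydroxy-14,15-dinorlabdan-13-one
Product: 15 6α,8α,18-tris(triethylsilyloxy)-14,15-dinorlabdan-13-one
Conditions: TESOTf (3.5 equiv), 2,6-lutidine, CH2Cl2, −78 → −20 °C
Reagents that add atoms: triethylsilyl triflate (CC[Si](CC)(CC)OS(=O)(=O)C(F)(F)F)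
Why: Silyl triflate and 2,6-lutidine silylate primary, hindered secondary and tertiary hydroxyls alike (O-silylation), and at low temperature this is much faster than enol silylation of the methyl ketone.

Step 10
Reactants: 15 6α,8α,18-tris(triethylsilyloxy)-14,15-dinorlabdan-13-one
Product: 16 ethyl (13E)-6α,8α,18-tris(triethylsilyloxy)labd-13-en-15-oate
Conditions: (EtO)2P(O)CH2CO2Et, NaH, THF, 0 → 50 °C; chromatographic removal of the minor Z ester
Reagents that add atoms: triethyl phosphonoacetate (CCOC(=O)CP(=O)(OCC)OCC)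
Why: Horner–Wadsworth–Emmons olefination of the unhindered methyl ketone gives the trisubstituted enoate, the E isomer being favoured because the ester group avoids the C12 chain in the oxaphosphetane, and the minor Z ester is separable at this stage.

Step 11
Reactants: 16 ethyl (13E)-6α,8α,18-tris(triethylsilyloxy)labd-13-en-15-oate
Product: 17 (13E)-6α,8α,18-tris(triethylsilyloxy)labd-13-en-15-ol
Conditions: i-Bu2AlH, CH2Cl2, −78 °C; aq. potassium sodium tartrate
Reagents that add atoms: none
Why: i-Bu2AlH reduces the conjugated ester by 1,2-addition to the allylic alcohol at low temperature (ester reduction) without affecting the silyl ethers or the alkene geometry.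

Step 12
Reactants: 17 (13E)-6α,8α,18-tris(triethylsilyloxy)labd-13-en-15-ol
Product: 19 (13E)-15-chloro-6α,8α,18-tris(triethylsilyloxy)labd-13-ene, via allylic mesylate 18 (not isolated)
Conditions: MsCl, LiCl, 2,4,6-collidine, DMF, 0 °C
Reagents that add atoms: lithium chloride ([Li+].[Cl-])
Why: Mesylation and SN2 displacement by chloride at the primary allylic carbon in one flask (Collington–Meyers conditions) gives the chloride without allylic transposition or E/Z change, the collidine keeping the medium safe for the silyl ethers.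

Step 13
Reactants: 19 (13E)-15-chloro-6α,8α,18-tris(triethylsilyloxy)labd-13-ene; 3 3-isopropoxycyclobut-3-ene-1,2-dione
Product: 21 4-hydroxy-3-isopropoxy-4-[(13E)-6α,8α,18-tris(triethylsilyloxy)labd-13-en-15-yl]cyclobut-2-en-1-one, via allylbarium chloride 20 (not isolated)
Conditions: BaI2, LiC12H10 (lithium biphenylide, 2 equiv per BaI2), THF, rt; then 19, −78 °C; then 3, −78 °C; aq. NH4Cl
Reagents that add atoms: none
Why: Yamamoto allylbarium addition: the allylbarium chloride formed from zerovalent barium at −78 °C reacts with carbonyl groups through its unsubstituted α-carbon C15 and keeps the E geometry, and it attacks the ketone carbonyl beside the isopropoxy-bearing carbon because the other carbonyl is a deactivated vinylogous ester; the new carbinol centre forms as both epimers, which is of no consequence.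

Step 14
Reactants: 21 4-hydroxy-3-isopropoxy-4-[(13E)-6α,8α,18-tris(triethylsilyloxy)labd-13-en-15-yl]cyclobut-2-en-1-one
Product: 23 4-hydroxy-3-methyl-4-[(13E)-6α,8α,18-tris(triethylsilyloxy)labd-13-en-15-yl]cyclobut-2-en-1-one, via cyclobutenediol 22 (not isolated)
Conditions: MeLi (2.5 equiv), THF, −78 °C; then 0.2 M aq. HCl to pH 3, THF, 0 °C
Reagents that add atoms: methyllithium ([Li]C); water (O)
Why: MeLi adds 1,2 to the vinylogous-ester carbonyl and dilute acid then ionises the new tertiary allylic hydroxyl, water adds at the isopropoxy carbon and isopropanol is lost (Stork–Danheiser transposition, the standard way from squarate adducts to cyclobutenones), which places the methyl on the carbon next to the carbinol and the carbonyl on its other side; the silyl ethers tolerate pH 3 at 0 °C for the short time needed.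

Step 15
Reactants: 23 4-hydroxy-3-methyl-4-[(13E)-6α,8α,18-tris(triethylsilyloxy)labd-13-en-15-yl]cyclobut-2-en-1-one
Product: 25 tris(triethylsilyl) ether of the target, via lead alkoxide 24 (not isolated)
Conditions: Pb(OAc)4 (1.3 equiv), toluene, 0 °C → rt, dark
Reagents that add atoms: none
Why: Ligand exchange gives the tetravalent-lead alkoxide of the strained carbinol, and heterolysis of its O–Pb bond (lead leaving as divalent Pb(OAc)2) is coupled to cleavage of the C5'–C2' bond, which releases the cyclobutene strain and leaves a C5' ketone tethered to a Z-alkenoyl (acylium) carbon C2'. The closest known reaction type is the Pb(OAc)4-mediated oxidative ring expansion of 4-hydroxycyclobut-2-enones to 5-acetoxy- and 5-ylidene-2(5H)-furanones, itself a strained variant of α-ketol cleavage. The lactone ring closes when the C5' keto oxygen attacks the acylium carbon C2' (five-membered, 5-exo-dig closure held in place by the Z C3'=C4' bond), so the former hydroxyl oxygen ends up between C5' and C2'. No stereocentre is created; the C5'=C15 geometry is decided when the oxocarbenium ion loses a C15 proton, and the Z isomer is favoured because the E isomer would press C14 against the C4' methyl. The step needs cleavage of the acyl bond C5'–C2' rather than the allyl bond C5'–C15 (secured by ring strain and acylium stabilisation) and proton loss rather than acetate capture (secured by the allylic C15–H bonds, whose loss extends conjugation to C13=C14). The silyl ethers and the trisubstituted alkene are inert to Pb(OAc)4 in toluene over the short reaction time.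

Step 16
Reactants: 25 tris(triethylsilyl) ether of the target
Product: 26 CNP0126806.1 (target)
Conditions: HF·pyridine, pyridine, THF, 0 °C → rt
Reagents that add atoms: none
Why: Fluoride cleaves the three Si–O bonds (desilylation) under buffered, weakly acidic conditions that spare the base- and light-sensitive Z-ylidene butenolide and the triene.

**Compound list**

1 | diisopropyl squarate (3,4-diisopropoxycyclobut-3-ene-1,2-dione) | CC(C)OC1=C(OC(C)C)C(=O)C1=O | starting material
2 | 4-hydroxy-2,3-diisopropoxycyclobut-2-en-1-one (racemic) | CC(C)OC1=C(OC(C)C)C(=O)C1O | intermediate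
3 | 3-isopropoxycyclobut-3-ene-1,2-dione (isopropyl semisquarate) | CC(C)OC1=CC(=O)C1=O | intermediate
4 | (+)-larixol; (13S)-labda-8(17),14-diene-6α,13-diol | C=C[C@@](C)(O)CC[C@@H]1[C@@]2(C)CCCC(C)(C)[C@@H]2[C@@H](O)CC1=C | starting material
5 | (13S)-8α,17-epoxylabd-14-ene-6α,13-diol | C=C[C@@](C)(O)CC[C@@H]1[C@@]2(C)CCCC(C)(C)[C@@H]2[C@@H](O)C[C@@]1(C3)O3 | intermediate
6 | (13S)-labd-14-ene-6α,8α,13-triol | C=C[C@@](C)(O)CC[C@@H]1[C@@]2(C)CCCC(C)(C)[C@@H]2[C@@H](O)C[C@@]1(C)O | intermediate
7 | 6α,8α-dihydroxy-14,15-dinorlabdan-13-one | CC(=O)CC[C@@H]1[C@@]2(C)CCCC(C)(C)[C@@H]2[C@@H](O)C[C@@]1(C)O | intermediate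
8 | 8α,13-epoxy-13-methoxy-14,15-dinorlabdan-6α-ol (cyclic methyl ketal; both C13 epimers) | COC1(C)CC[C@@H]2[C@@]3(C)CCCC(C)(C)[C@@H]3[C@@H](O)C[C@@]2(C)O1 | intermediate
9 | 6α-hypoiodite of 8 (alkyl hypoiodite) | COC1(C)CC[C@@H]2[C@@]3(C)CCCC(C)(C)[C@@H]3[C@@H](OI)C[C@@]2(C)O1 | intermediate
10 | 18-iodo-8α,13-epoxy-13-methoxy-14,15-dinorlabdan-6α-ol | COC1(C)CC[C@@H]2[C@@]3(C)CCC[C@@](C)(CI)[C@@H]3[C@@H](O)C[C@@]2(C)O1 | intermediate
11 | 6α,18:8α,13-diepoxy-13-methoxy-14,15-dinorlabdane | COC1(C)CC[C@@H]2[C@@]3(C)CCC[C@@](C)(CO4)[C@@H]3[C@@H]4C[C@@]2(C)O1 | intermediate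
12 | 8α,13-epoxy-13-methoxy-14,15-dinorlabdan-18,6α-olide | COC1(C)CC[C@@H]2[C@@]3(C)CCC[C@@](C)(C(=O)O4)[C@@H]3[C@@H]4C[C@@]2(C)O1 | intermediate
13 | 8α,13-epoxy-13-methoxy-14,15-dinorlabdane-6α,18-diol | COC1(C)CC[C@@H]2[C@@]3(C)CCC[C@@](C)(CO)[C@@H]3[C@@H](O)C[C@@]2(C)O1 | intermediate
14 | 6α,8α,18-trihydroxy-14,15-dinorlabdan-13-one | CC(=O)CC[C@@H]1[C@@]2(C)CCC[C@@](C)(CO)[C@@H]2[C@@H](O)C[C@@]1(C)O | intermediate
15 | 6α,8α,18-tris(triethylsilyloxy)-14,15-dinorlabdan-13-one | CC(=O)CC[C@@H]1[C@@]2(C)CCC[C@@](C)(CO[Si](CC)(CC)CC)[C@@H]2[C@@H](O[Si](CC)(CC)CC)C[C@@]1(C)O[Si](CC)(CC)CC | intermediate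
16 | ethyl (13E)-6α,8α,18-tris(triethylsilyloxy)labd-13-en-15-oate | CCOC(=O)/C=C(\C)CC[C@@H]1[C@@]2(C)CCC[C@@](C)(CO[Si](CC)(CC)CC)[C@@H]2[C@@H](O[Si](CC)(CC)CC)C[C@@]1(C)O[Si](CC)(CC)CC | intermediate
17 | (13E)-6α,8α,18-tris(triethylsilyloxy)labd-13-en-15-ol | OC/C=C(\C)CC[C@@H]1[C@@]2(C)CCC[C@@](C)(CO[Si](CC)(CC)CC)[C@@H]2[C@@H](O[Si](CC)(CC)CC)C[C@@]1(C)O[Si](CC)(CC)CC | intermediate
18 | (13E)-6α,8α,18-tris(triethylsilyloxy)labd-13-en-15-yl methanesulfonate | CS(=O)(=O)OC/C=C(\C)CC[C@@H]1[C@@]2(C)CCC[C@@](C)(CO[Si](CC)(CC)CC)[C@@H]2[C@@H](O[Si](CC)(CC)CC)C[C@@]1(C)O[Si](CC)(CC)CC | intermediate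
19 | (13E)-15-chloro-6α,8α,18-tris(triethylsilyloxy)labd-13-ene | ClC/C=C(\C)CC[C@@H]1[C@@]2(C)CCC[C@@](C)(CO[Si](CC)(CC)CC)[C@@H]2[C@@H](O[Si](CC)(CC)CC)C[C@@]1(C)O[Si](CC)(CC)CC | intermediate
20 | [(13E)-6α,8α,18-tris(triethylsilyloxy)labd-13-en-15-yl]barium chloride | Cl[Ba]C/C=C(\C)CC[C@@H]1[C@@]2(C)CCC[C@@](C)(CO[Si](CC)(CC)CC)[C@@H]2[C@@H](O[Si](CC)(CC)CC)C[C@@]1(C)O[Si](CC)(CC)CC | intermediate
21 | 4-hydroxy-3-isopropoxy-4-[(13E)-6α,8α,18-tris(triethylsilyloxy)labd-13-en-15-yl]cyclobut-2-en-1-one (both carbinol epimers) | CC(C)OC1=CC(=O)C1(O)C/C=C(\C)CC[C@@H]1[C@@]2(C)CCC[C@@](C)(CO[Si](CC)(CC)CC)[C@@H]2[C@@H](O[Si](CC)(CC)CC)C[C@@]1(C)O[Si](CC)(CC)CC | intermediate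
22 | 3-isopropoxy-1-methyl-4-[(13E)-6α,8α,18-tris(triethylsilyloxy)labd-13-en-15-yl]cyclobut-2-ene-1,4-diol | CC(C)OC1=CC(C)(O)C1(O)C/C=C(\C)CC[C@@H]1[C@@]2(C)CCC[C@@](C)(CO[Si](CC)(CC)CC)[C@@H]2[C@@H](O[Si](CC)(CC)CC)C[C@@]1(C)O[Si](CC)(CC)CC | intermediate
23 | 4-hydroxy-3-methyl-4-[(13E)-6α,8α,18-tris(triethylsilyloxy)labd-13-en-15-yl]cyclobut-2-en-1-one (both carbinol epimers) | CC1=CC(=O)C1(O)C/C=C(\C)CC[C@@H]1[C@@]2(C)CCC[C@@](C)(CO[Si](CC)(CC)CC)[C@@H]2[C@@H](O[Si](CC)(CC)CC)C[C@@]1(C)O[Si](CC)(CC)CC | intermediate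
24 | triacetoxylead alkoxide of 23 (tetravalent lead) | CC1=CC(=O)C1(O[Pb](OC(C)=O)(OC(C)=O)OC(C)=O)C/C=C(\C)CC[C@@H]1[C@@]2(C)CCC[C@@](C)(CO[Si](CC)(CC)CC)[C@@H]2[C@@H](O[Si](CC)(CC)CC)C[C@@]1(C)O[Si](CC)(CC)CC | intermediate
25 | tris(triethylsilyl) ether of the target | CC1=CC(=O)O/C1=C\C=C(/C)CC[C@@H]1[C@@]2(C)CCC[C@@](C)(CO[Si](CC)(CC)CC)[C@@H]2[C@@H](O[Si](CC)(CC)CC)C[C@@]1(C)O[Si](CC)(CC)CC | intermediate
26 | CNP0126806.1 | CC1=CC(=O)O/C1=C\C=C(/C)CC[C@@H]1[C@@]2(C)CCC[C@@](C)(CO)[C@@H]2[C@@H](O)C[C@@]1(C)O | target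

**Step count and risks**

Total: 16 steps. Longest linear sequence: 15 steps (steps 2–16 from larixol); the one-step semisquarate branch (step 1) enters at step 13.

Most likely to fail, in this order:

Step 15. The lead alkoxide may fragment on the allyl side and lose the C15 chain, the oxocarbenium ion may capture acetate instead of losing the C15 proton, or the silyl ethers may suffer from the acetic acid released. The fallback builds the lactone by vinylogous aldol condensation and sets out from allylic alcohol 17. MnO2 in CH2Cl2 gives the (13E)-enal F1. 4-Methylfuran-2(5H)-one, TBSOTf and i-Pr2NEt form the 2-silyloxyfuran in the flask, which adds through its C5 to the aldehyde to give the silylated aldol F2. DBU then eliminates the silanol to the Z-ylidene butenolide, which is compound 25, and step 16 follows.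

Step 13. The allylbarium may lose regio- or geometric integrity (attack through C13, E/Z equilibration), couple with unreacted chloride, or the activated barium may reduce the dione. The fallback forms C13=C14 by cross-metathesis instead of joining C15 to C5' through an allyl metal, and sets out from ketone 15 and semisquarate 3. Methylenation of 15 (Ph3P=CH2, THF) gives the terminal 2-methylalk-1-ene F3. Allylmagnesium bromide adds to 3 (THF, −78 °C; an unsubstituted allyl group poses no regiochemical question) to give the allyl hydroxycyclobutenone F4. Cross-metathesis of the two with the second-generation Hoveyda–Grubbs catalyst (CH2Cl2, 40 °C) comes back to the route at 21, and steps 14–16 follow. The geometry of this trisubstituted alkene is only moderately controlled in metathesis, so the isomers would have to be separated at 21 or 23.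

Step 6. The alkoxy radical may undergo β-scission of C5–C6 instead of hydrogen transfer, or the mixed ketal may lose methanol in the acetic acid/iodine medium and the resulting enol ether be consumed. The fallback oxidises C18 by directed C–H silylation instead of radical chemistry and sets out from 8. Et2SiH2 with [Ir(cod)OMe]2 (cat.) gives the diethylhydrosilyl ether F5. [Rh(cod)Cl]2/Xantphos (cat.) with norbornene as hydrogen acceptor closes the six-membered oxasilinane F6 by silylation of the δ C–H bond of the 4α-methyl. Tamao–Fleming oxidation (H2O2, KHCO3, KF, THF/MeOH) gives diol ketal 13, which is hydrolysed as in the second stage of step 8 to reach 14; steps 6 and 7 and the LiAlH4 stage are bypassed.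

**Further compounds**

F1 | step 15 | (13E)-6α,8α,18-tris(triethylsilyloxy)labd-13-en-15-al | O=C/C=C(\C)CC[C@@H]1[C@@]2(C)CCC[C@@](C)(CO[Si](CC)(CC)CC)[C@@H]2[C@@H](O[Si](CC)(CC)CC)C[C@@]1(C)O[Si](CC)(CC)CC
F2 | step 15 | 4-methyl-5-[(13E)-15-(tert-butyldimethylsilyloxy)-6α,8α,18-tris(triethylsilyloxy)labd-13-en-15-yl]furan-2(5H)-one (diastereomer mixture at C5' and C15) | CC1=CC(=O)OC1C(O[Si](C)(C)C(C)(C)C)/C=C(\C)CC[C@@H]1[C@@]2(C)CCC[C@@](C)(CO[Si](CC)(CC)CC)[C@@H]2[C@@H](O[Si](CC)(CC)CC)C[C@@]1(C)O[Si](CC)(CC)CC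
F3 | step 13 | 6α,8α,18-tris(triethylsilyloxy)-15-norlabd-13-ene (terminal 2-methylalk-1-ene) | C=C(C)CC[C@@H]1[C@@]2(C)CCC[C@@](C)(CO[Si](CC)(CC)CC)[C@@H]2[C@@H](O[Si](CC)(CC)CC)C[C@@]1(C)O[Si](CC)(CC)CC
F4 | step 13 | 4-allyl-4-hydroxy-3-isopropoxycyclobut-2-en-1-one (racemic) | CC(C)OC1=CC(=O)C1(O)CC=C
F5 | step 6 | 6α-(diethylsilyloxy)-8α,13-epoxy-13-methoxy-14,15-dinorlabdane | COC1(C)CC[C@@H]2[C@@]3(C)CCCC(C)(C)[C@@H]3[C@@H](O[SiH](CC)CC)C[C@@]2(C)O1
F6 | step 6 | 6α-O,18-C-(diethylsilanediyl)-bridged oxasilinane of the cyclic methyl ketal | COC1(C)CC[C@@H]2[C@@]3(C)CCC[C@@](C)(C[Si](CC)(CC)O4)[C@@H]3[C@@H]4C[C@@]2(C)O1
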